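## Retrosynthetic overview

1. Target 23 ⇐ O-sulfation of hydroxy acid 21.
2. 21 ⇐ intramolecular Diels–Alder reaction of hexaenoic acid 20; rings A and B close in the same step (bonds C7–C12 and C6–C15 of the chain).
3. 20 ⇐ Heck coupling of (E)-alkenyl iodide 18 with penta-2,4-dienoic acid; 18 ⇐ terminal alkyne 16 ⇐ (Z)-enol carbamate 14.
4. 14 ⇐ key C8–C9 bond: sparteine-mediated homoaldol reaction of a metalated crotyl carbamate (homoenolate equivalent) with trienal 8, which sets both tether stereocentres.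
5. 8 ⇐ Claisen rearrangement of the vinyl ether of trienol 5 ⇐ dienal 3 ⇐ tiglic aldehyde.

Assumption: the sparteine-mediated crotyl carbamate homoaldol follows its established sense ((−)-sparteine gives (3S,4R) adducts), so commercial (+)-sparteine is used for the (3R,4S) series; the target is isolated as the free acid drawn.

## Route

Step 1
Reactants: 1 (2E)-2-methylbut-2-enal; 2 2-(triphenylphosphoranylidene)propanal
Product: 3 (2E,4E)-2,4-dimethylhexa-2,4-dienal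
Conditions: PhMe, 110 °C, 16 h
Reagents that add atoms: none
Why: Wittig olefination with a formyl-stabilised ylide gives the (E)-trisubstituted enal, and the α-branched dienal product is too hindered to react a second time.

Step 2
Reactants: 3 (2E,4E)-2,4-dimethylhexa-2,4-dienal; 4 vinylmagnesium bromide
Product: 5 (4E,6E)-4,6-dimethylocta-1,4,6-trien-3-ol (racemic)
Conditions: THF, −78 → 0 °C; aq. NH4Cl
Reagents that add atoms: none
Why: Grignard 1,2-addition to the enal; the new carbinol centre is racemic and is destroyed in step 3.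

Step 3
Reactants: 5 (4E,6E)-4,6-dimethylocta-1,4,6-trien-3-ol; 6 ethyl vinyl ether
Product: 8 (4E,6E,8E)-6,8-dimethyldeca-4,6,8-trienal, via allyl vinyl ether 7 (not isolated)
Conditions: Hg(OAc)2 (5 mol%), NaOAc, neat 6, sealed tube, 40 °C then 120 °C
Reagents that add atoms: none
Why: Transetherification followed by Claisen [3,3]-rearrangement through the unsubstituted vinyl terminus; the chair transition state with the dienyl group equatorial gives the new (4E)-alkene and a conjugated triene.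

Step 4
Reactants: 9 (2E)-but-2-en-1-ol; 10 N,N-di(propan-2-yl)carbamoyl chloride
Product: 11 (2E)-but-2-en-1-yl N,N-di(propan-2-yl)carbamate
Conditions: NaH, THF, 0 → 65 °C
Reagents that add atoms: none
Why: Carbamoylation of the sodium alkoxide (nucleophilic acyl substitution); the alkene geometry is untouched.

Step 5
Reactants: 11 (2E)-but-2-en-1-yl N,N-di(propan-2-yl)carbamate; 8 (4E,6E,8E)-6,8-dimethyldeca-4,6,8-trienal
Product: 14 (1Z,3R,4S,7E,9E,11E)-4-hydroxy-3,9,11-trimethyltrideca-1,7,9,11-tetraen-1-yl N,N-di(propan-2-yl)carbamate, via lithiated carbamate 12 (not isolated), via allyltitanium reagent 13 (not isolated)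
Conditions: n-BuLi, (+)-sparteine, pentane/cyclohexane, −78 °C, 3 h (crystallisation); Ti(OiPr)4, −78 °C; then 8, −78 → −20 °C; aq. HCl
Reagents that add atoms: none
Why: Hoppe homoaldol reaction: the 1-oxyallyl anion is a homoenolate equivalent, so the carbon β to the latent aldehyde (normally electrophilic) attacks the aldehyde carbon of 8; one epimer of the lithium–sparteine complex crystallises, titanation inverts it, and γ-attack through a Zimmerman–Traxler chair gives the (Z)-enol carbamate with anti (3R,4S) centres (about 90% ee expected).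

Step 6
Reactants: 14 (1Z,3R,4S,7E,9E,11E)-4-hydroxy-3,9,11-trimethyltrideca-1,7,9,11-tetraen-1-yl N,N-di(propan-2-yl)carbamate
Product: 16 (3R,4S,7E,9E,11E)-3,9,11-trimethyltrideca-7,9,11-trien-1-yn-4-ol, via dilithiated enol carbamate 15 (not isolated)
Conditions: t-BuLi (3.2 equiv), THF, −78 → −30 °C; aq. NH4Cl
Reagents that add atoms: none
Why: After O-deprotonation, carbamate-directed α-lithiation of the enol carbamate and Fritsch–Buttenberg–Wiechell-type loss of lithium carbamate give the acetylide, protonated on work-up; both stereocentres are untouched.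

Step 7
Reactants: 16 (3R,4S,7E,9E,11E)-3,9,11-trimethyltrideca-7,9,11-trien-1-yn-4-ol
Product: 18 (1E,3R,4S,7E,9E,11E)-1-iodo-3,9,11-trimethyltrideca-1,7,9,11-tetraen-4-ol, via alkenylzirconocene 17 (not isolated)
Conditions: Cp2Zr(H)Cl (2.3 equiv), THF, rt, dark; I2 (1.05 equiv), −78 → 0 °C; aq. Na2S2O3
Reagents that add atoms: iodine, [I][I]
Why: Hydrozirconation (syn addition, Zr at the terminal carbon; the first equivalent is consumed by the hydroxyl) then iodinolysis with retention gives the (E)-alkenyl iodide, and the trisubstituted triene is inert to the hydride.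

Step 8
Reactants: 18 (1E,3R,4S,7E,9E,11E)-1-iodo-3,9,11-trimethyltrideca-1,7,9,11-tetraen-4-ol; 19 (2E)-penta-2,4-dienoic acid
Product: 20 (2E,4E,6E,8R,9S,12E,14E,16E)-9-hydroxy-8,14,16-trimethyloctadeca-2,4,6,12,14,16-hexaenoic acid
Conditions: Pd(OAc)2 (10 mol%), K2CO3, Bu4NCl, DMF, 40 °C, dark; aq. citric acid
Reagents that add atoms: none
Why: Heck reaction under ligand-free phase-transfer (Jeffery) conditions: the alkenylpalladium from 18 (geometry retained) adds to the terminal CH2 of the dienoate and β-hydride elimination restores the conjugated (2E,4E,6E)-triene.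

Step 9
Reactants: 20 (2E,4E,6E,8R,9S,12E,14E,16E)-9-hydroxy-8,14,16-trimethyloctadeca-2,4,6,12,14,16-hexaenoic acid
Product: 21 (2E,4E)-5-[(1S,2S,4aS,7S,8R,8aR)-2-[(2E)-but-2-en-2-yl]-7-hydroxy-3,8-dimethyl-1,2,4a,5,6,7,8,8a-octahydronaphthalen-1-yl]penta-2,4-dienoic acid
Conditions: PhMe (0.005 M), BHT, 110 °C, 36 h; chromatography
Reagents that add atoms: none
Why: Thermal intramolecular Diels–Alder reaction (type 1): suprafacial addition of the (12E,14E)-diene to the (6E)-alkene fixes H-2/H-4a cis and H-1/H-8a trans, a chair-like tether with the C8 methyl equatorial and the hydroxyl axial sets C8–Me trans to C1, and the tether-endo (acid chain exo) transition state gives the cis ring fusion of 21; the acid-endo mode gives the trans-fused isomer in a comparable amount, which is separated.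

Step 10
Reactants: 21 (2E,4E)-5-[(1S,2S,4aS,7S,8R,8aR)-2-[(2E)-but-2-en-2-yl]-7-hydroxy-3,8-dimethyl-1,2,4a,5,6,7,8,8a-octahydronaphthalen-1-yl]penta-2,4-dienoic acid
Product: 23 (2E,4E)-5-[(1S,2S,4aS,7S,8R,8aR)-2-[(2E)-but-2-en-2-yl]-3,8-dimethyl-7-(sulfooxy)-1,2,4a,5,6,7,8,8a-octahydronaphthalen-1-yl]penta-2,4-dienoic acid, via pyridinium sulfate salt 22 (not isolated)
Conditions: SO3·pyridine (4 equiv), pyridine, 0 °C → rt; H2O; Dowex 50W (H+ form), 0 °C; lyophilise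
Reagents that add atoms: sulfur trioxide–pyridine complex, [O-]S(=O)(=O)[n+]1ccccc1
Why: O-sulfation of the secondary alcohol with retention at C7 (only the O–S bond forms); any acyl sulfate at the carboxyl group is hydrolysed by the water quench and ion exchange gives the free acid.

## Compound list

1 | (2E)-2-methylbut-2-enal (tiglic aldehyde) | C/C=C(\C)C=O | starting material
2 | 2-(triphenylphosphoranylidene)propanal | CC(C=O)=P(c1ccccc1)(c1ccccc1)c1ccccc1 | starting material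
3 | (2E,4E)-2,4-dimethylhexa-2,4-dienal | C/C=C(\C)/C=C(\C)C=O | intermediate
4 | vinylmagnesium bromide | C=C[Mg]Br | starting material
5 | (4E,6E)-4,6-dimethylocta-1,4,6-trien-3-ol (racemic) | C=CC(O)/C(C)=C/C(C)=C/C | intermediate
6 | ethyl vinyl ether | C=COCC | starting material
7 | (4E,6E)-3-(ethenyloxy)-4,6-dimethylocta-1,4,6-triene (racemic) | C=COC(C=C)/C(C)=C/C(C)=C/C | intermediate (not isolated)
8 | (4E,6E,8E)-6,8-dimethyldeca-4,6,8-trienal | O=CCC/C=C/C(C)=C/C(C)=C/C | intermediate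
9 | (2E)-but-2-en-1-ol | C/C=C/CO | starting material
10 | N,N-di(propan-2-yl)carbamoyl chloride | CC(C)N(C(C)C)C(Cl)=O | starting material
11 | (2E)-but-2-en-1-yl N,N-di(propan-2-yl)carbamate | C/C=C/COC(=O)N(C(C)C)C(C)C | intermediate
12 | (1R,2E)-1-lithiobut-2-en-1-yl N,N-di(propan-2-yl)carbamate, (+)-sparteine complex (ligand omitted from the SMILES) | C/C=C/[C@@H]([Li])OC(=O)N(C(C)C)C(C)C | intermediate (not isolated)
13 | (1S,2E)-1-[tri(propan-2-yloxy)titanio]but-2-en-1-yl N,N-di(propan-2-yl)carbamate | C/C=C/[C@H]([Ti](OC(C)C)(OC(C)C)OC(C)C)OC(=O)N(C(C)C)C(C)C | intermediate (not isolated)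
14 | (1Z,3R,4S,7E,9E,11E)-4-hydroxy-3,9,11-trimethyltrideca-1,7,9,11-tetraen-1-yl N,N-di(propan-2-yl)carbamate | CC(C)N(C(C)C)C(=O)O/C=C\[C@@H](C)[C@@H](O)CC/C=C/C(C)=C/C(C)=C/C | intermediate
15 | O,C1-dilithio derivative of 14 (lithium alkoxide, 1-lithio enol carbamate) | CC(C)N(C(C)C)C(=O)O/C([Li])=C\[C@@H](C)[C@@H](O[Li])CC/C=C/C(C)=C/C(C)=C/C | intermediate (not isolated)
16 | (3R,4S,7E,9E,11E)-3,9,11-trimethyltrideca-7,9,11-trien-1-yn-4-ol | C#C[C@@H](C)[C@@H](O)CC/C=C/C(C)=C/C(C)=C/C | intermediate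
17 | (1E)-alkenyl(chloro)zirconocene of 16, hydroxyl as chlorozirconocene alkoxide (cyclopentadienyl rings written σ-bonded) | Cl[Zr](C1C=CC=C1)(C1C=CC=C1)/C=C/[C@@H](C)[C@@H](O[Zr](Cl)(C1C=CC=C1)C1C=CC=C1)CC/C=C/C(C)=C/C(C)=C/C | intermediate (not isolated)
18 | (1E,3R,4S,7E,9E,11E)-1-iodo-3,9,11-trimethyltrideca-1,7,9,11-tetraen-4-ol | I/C=C/[C@@H](C)[C@@H](O)CC/C=C/C(C)=C/C(C)=C/C | intermediate
19 | (2E)-penta-2,4-dienoic acid | OC(=O)/C=C/C=C | starting material
20 | (2E,4E,6E,8R,9S,12E,14E,16E)-9-hydroxy-8,14,16-trimethyloctadeca-2,4,6,12,14,16-hexaenoic acid | OC(=O)/C=C/C=C/C=C/[C@@H](C)[C@@H](O)CC/C=C/C(C)=C/C(C)=C/C | intermediate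
21 | (2E,4E)-5-[(1S,2S,4aS,7S,8R,8aR)-2-[(2E)-but-2-en-2-yl]-7-hydroxy-3,8-dimethyl-1,2,4a,5,6,7,8,8a-octahydronaphthalen-1-yl]penta-2,4-dienoic acid | C/C=C(\C)[C@H]1C(C)=C[C@H]2CC[C@H](O)[C@H](C)[C@H]2[C@@H]1/C=C/C=C/C(=O)O | intermediate
22 | pyridinium salt of the C7 sulfate monoester of 21 | C/C=C(\C)[C@H]1C(C)=C[C@H]2CC[C@H](OS(=O)(=O)[O-])[C@H](C)[C@H]2[C@@H]1/C=C/C=C/C(=O)O.c1cc[nH+]cc1 | intermediate (not isolated)
23 | (2E,4E)-5-[(1S,2S,4aS,7S,8R,8aR)-2-[(2E)-but-2-en-2-yl]-3,8-dimethyl-7-(sulfooxy)-1,2,4a,5,6,7,8,8a-octahydronaphthalen-1-yl]penta-2,4-dienoic acid | C/C=C(\C)[C@H]1C(C)=C[C@H]2CC[C@H](OS(=O)(=O)O)[C@H](C)[C@H]2[C@@H]1/C=C/C=C/C(=O)O | target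

## Count and risks

Total steps: 10. Longest linear sequence: 9 (steps 1, 2, 3, 5, 6, 7, 8, 9, 10).

**Step 9 (ring fusion selectivity).** A thermal cyclisation of an (E)-dienophile with a terminal activating group has little endo/exo bias, so the cis-fused 21 is expected as roughly half of the adduct mixture at best; Lewis acids would favour the trans-fused isomer. The fallback sets out from 16 and comes back at 21, using a (Z)-dienophile so that the endo rule and the tether agree.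
- 16 is silylated (TBSCl, imidazole) to tert-butyl(dimethyl){[(3R,4S,7E,9E,11E)-3,9,11-trimethyltrideca-7,9,11-trien-1-yn-4-yl]oxy}silane F1.
- n-BuLi then ClCO2Me gives methyl (4R,5S,8E,10E,12E)-5-[(tert-butyldimethylsilyl)oxy]-4,10,12-trimethyltetradeca-8,10,12-trien-2-ynoate F2.
- Semihydrogenation (H2, Pd/CaCO3 poisoned with Pb(OAc)2, quinoline) gives methyl (2Z,4R,5S,8E,10E,12E)-5-[(tert-butyldimethylsilyl)oxy]-4,10,12-trimethyltetradeca-2,8,10,12-tetraenoate F3.
- Me2AlCl (CH2Cl2, −78 → 0 °C) promotes the endo cycloaddition, ester and tether on the same side, to cis-fused methyl (1R,2S,4aS,7S,8R,8aS)-2-[(2E)-but-2-en-2-yl]-7-[(tert-butyldimethylsilyl)oxy]-3,8-dimethyl-1,2,4a,5,6,7,8,8a-octahydronaphthalene-1-carboxylate F4.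
- NaOMe/MeOH epimerises C1 to give methyl (1S,2S,4aS,7S,8R,8aS)-2-[(2E)-but-2-en-2-yl]-7-[(tert-butyldimethylsilyl)oxy]-3,8-dimethyl-1,2,4a,5,6,7,8,8a-octahydronaphthalene-1-carboxylate F5.
- iBu2AlH at −78 °C gives (1S,2S,4aS,7S,8R,8aS)-2-[(2E)-but-2-en-2-yl]-7-[(tert-butyldimethylsilyl)oxy]-3,8-dimethyl-1,2,4a,5,6,7,8,8a-octahydronaphthalene-1-carbaldehyde F6.
- Horner–Wadsworth–Emmons reaction with triethyl 4-phosphonocrotonate and LiN(SiMe3)2 gives ethyl (2E,4E)-5-[(1S,2S,4aS,7S,8R,8aR)-2-[(2E)-but-2-en-2-yl]-7-[(tert-butyldimethylsilyl)oxy]-3,8-dimethyl-1,2,4a,5,6,7,8,8a-octahydronaphthalen-1-yl]penta-2,4-dienoate F7.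
- Bu4NF gives ethyl (2E,4E)-5-[(1S,2S,4aS,7S,8R,8aR)-2-[(2E)-but-2-en-2-yl]-7-hydroxy-3,8-dimethyl-1,2,4a,5,6,7,8,8a-octahydronaphthalen-1-yl]penta-2,4-dienoate F8, and LiOH (THF/H2O) then gives 21.

**Step 6 (t-BuLi in the presence of a free alkoxide and a conjugated triene).** Carbolithiation of the triene or incomplete elimination would lower the yield. The fallback sets out from 8 and comes back at 16: commercial (S)-but-3-yn-2-ol is mesylated to (2S)-but-3-yn-2-yl methanesulfonate F9, which is coupled with 8 by polarity reversal of the propargylic electrophile (Pd(PPh3)4 cat., Et2Zn, THF, −78 → −20 °C). Anti oxidative addition followed by syn addition of the allenylzinc to the aldehyde should give the anti (3R,4S) homopropargylic alcohol 16 directly.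

**Step 8 (Heck coupling on a polyene with a free dienoic acid).** Allylpalladium trapping, double-bond isomerisation or polymerisation of 19 are possible. The fallback sets out from 16 and comes back at 20, replacing the coupling by olefination.
- The dianion of 16 (n-BuLi, 2.1 equiv) adds to paraformaldehyde to give (4R,5S,8E,10E,12E)-4,10,12-trimethyltetradeca-8,10,12-trien-2-yne-1,5-diol F10.
- LiAlH4 (THF) reduces the propargylic alcohol to (2E,4R,5S,8E,10E,12E)-4,10,12-trimethyltetradeca-2,8,10,12-tetraene-1,5-diol F11.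
- MnO2 oxidises only the allylic alcohol to (2E,4R,5S,8E,10E,12E)-5-hydroxy-4,10,12-trimethyltetradeca-2,8,10,12-tetraenal F12, which is used at once.
- Triethyl 4-phosphonocrotonate and LiN(SiMe3)2 (−78 → 0 °C) give ethyl (2E,4E,6E,8R,9S,12E,14E,16E)-9-hydroxy-8,14,16-trimethyloctadeca-2,4,6,12,14,16-hexaenoate F13, and LiOH at 0 °C then gives 20.

## Further compounds

F1 | step 9 | tert-butyl(dimethyl){[(3R,4S,7E,9E,11E)-3,9,11-trimethyltrideca-7,9,11-trien-1-yn-4-yl]oxy}silane | C#C[C@@H](C)[C@@H](O[Si](C)(C)C(C)(C)C)CC/C=C/C(C)=C/C(C)=C/C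
F2 | step 9 | methyl (4R,5S,8E,10E,12E)-5-[(tert-butyldimethylsilyl)oxy]-4,10,12-trimethyltetradeca-8,10,12-trien-2-ynoate | COC(=O)C#C[C@@H](C)[C@@H](O[Si](C)(C)C(C)(C)C)CC/C=C/C(C)=C/C(C)=C/C
F3 | step 9 | methyl (2Z,4R,5S,8E,10E,12E)-5-[(tert-butyldimethylsilyl)oxy]-4,10,12-trimethyltetradeca-2,8,10,12-tetraenoate | COC(=O)/C=C\[C@@H](C)[C@@H](O[Si](C)(C)C(C)(C)C)CC/C=C/C(C)=C/C(C)=C/C
F4 | step 9 | methyl (1R,2S,4aS,7S,8R,8aS)-2-[(2E)-but-2-en-2-yl]-7-[(tert-butyldimethylsilyl)oxy]-3,8-dimethyl-1,2,4a,5,6,7,8,8a-octahydronaphthalene-1-carboxylate | C/C=C(\C)[C@H]1C(C)=C[C@H]2CC[C@H](O[Si](C)(C)C(C)(C)C)[C@H](C)[C@H]2[C@H]1C(=O)OC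
F5 | step 9 | methyl (1S,2S,4aS,7S,8R,8aS)-2-[(2E)-but-2-en-2-yl]-7-[(tert-butyldimethylsilyl)oxy]-3,8-dimethyl-1,2,4a,5,6,7,8,8a-octahydronaphthalene-1-carboxylate | C/C=C(\C)[C@H]1C(C)=C[C@H]2CC[C@H](O[Si](C)(C)C(C)(C)C)[C@H](C)[C@H]2[C@@H]1C(=O)OC
F6 | step 9 | (1S,2S,4aS,7S,8R,8aS)-2-[(2E)-but-2-en-2-yl]-7-[(tert-butyldimethylsilyl)oxy]-3,8-dimethyl-1,2,4a,5,6,7,8,8a-octahydronaphthalene-1-carbaldehyde | C/C=C(\C)[C@H]1C(C)=C[C@H]2CC[C@H](O[Si](C)(C)C(C)(C)C)[C@H](C)[C@H]2[C@@H]1C=O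
F7 | step 9 | ethyl (2E,4E)-5-[(1S,2S,4aS,7S,8R,8aR)-2-[(2E)-but-2-en-2-yl]-7-[(tert-butyldimethylsilyl)oxy]-3,8-dimethyl-1,2,4a,5,6,7,8,8a-octahydronaphthalen-1-yl]penta-2,4-dienoate | C/C=C(\C)[C@H]1C(C)=C[C@H]2CC[C@H](O[Si](C)(C)C(C)(C)C)[C@H](C)[C@H]2[C@@H]1/C=C/C=C/C(=O)OCC
F8 | step 9 | ethyl (2E,4E)-5-[(1S,2S,4aS,7S,8R,8aR)-2-[(2E)-but-2-en-2-yl]-7-hydroxy-3,8-dimethyl-1,2,4a,5,6,7,8,8a-octahydronaphthalen-1-yl]penta-2,4-dienoate | C/C=C(\C)[C@H]1C(C)=C[C@H]2CC[C@H](O)[C@H](C)[C@H]2[C@@H]1/C=C/C=C/C(=O)OCC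
F9 | step 6 | (2S)-but-3-yn-2-yl methanesulfonate | C#C[C@H](C)OS(C)(=O)=O
F10 | step 8 | (4R,5S,8E,10E,12E)-4,10,12-trimethyltetradeca-8,10,12-trien-2-yne-1,5-diol | OCC#C[C@@H](C)[C@@H](O)CC/C=C/C(C)=C/C(C)=C/C
F11 | step 8 | (2E,4R,5S,8E,10E,12E)-4,10,12-trimethyltetradeca-2,8,10,12-tetraene-1,5-diol | OC/C=C/[C@@H](C)[C@@H](O)CC/C=C/C(C)=C/C(C)=C/C
F12 | step 8 | (2E,4R,5S,8E,10E,12E)-5-hydroxy-4,10,12-trimethyltetradeca-2,8,10,12-tetraenal | O=C/C=C/[C@@H](C)[C@@H](O)CC/C=C/C(C)=C/C(C)=C/C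
F13 | step 8 | ethyl (2E,4E,6E,8R,9S,12E,14E,16E)-9-hydroxy-8,14,16-trimethyloctadeca-2,4,6,12,14,16-hexaenoate | CCOC(=O)/C=C/C=C/C=C/[C@@H](C)[C@@H](O)CC/C=C/C(C)=C/C(C)=C/C
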